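**Remark.** Butylshikonin is read as the butanoate of (R)-shikonin, which is what the SMILES shows. Quinone numbering is used throughout: C1 and C4 are the carbonyl carbons, the side chain is on C2, C1′ is the stereocentre, ring A is C4a–C8a (OH on C5 and C8), ring B is the quinone ring.

## Retrosynthetic overview

1. The butanoate on C1′ and the C5/C8 phenols (held as MOM ethers) are adjusted last; before that, ring B is carried as a hydroquinone and unmasked by fluoride and Ag2O.
2. Ring B is cut at C1–C2 and C4–C4a (and at C3–C4): a silicon-tethered intramolecular Dötz benzannulation of an aryl(siloxy)carbene–Cr(CO)5 complex, with C1 as the carbene carbon, C2/C3 as a terminal alkyne and C4 as a CO ligand.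
3. Enabling feature: the oxygen on C1 and the oxygen on C1′ flank C2 in a 1,3-relationship (O–C1–C2–C1′–O), so one i-Pr2Si unit bridges them as a six-membered 1,3,2-dioxasiline; this puts C2 on the carbene carbon, and the one free ortho C–H of ring A (C4a) takes the ketene carbon C4.
4. Fragments: an aroylchromate from hydroquinone bis-MOM ether and Cr(CO)6; (R)-6-methylhept-5-en-1-yn-3-ol from 4-methylpent-3-enoic acid by Weinreb ynone synthesis and asymmetric transfer hydrogenation, which sets C1′.
5. Ring order: ring A is bought; the dioxasiline ring and ring B form together in the key step; the dioxasiline ring is removed in the step after.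

Key step: step 8

## Route

Step 1
Reactants: 1 hydroquinone
Product: 2 1,4-bis(methoxymethoxy)benzene
Conditions: NaH, MOMCl, DMF, 0 °C → rt
Reagents that add atoms: chloromethyl methyl ether, COCCl
Why: Double Williamson-type O-alkylation of the bis-phenoxide should give the bis-acetal, which later directs lithiation and tolerates organolithium, chromium carbonyl, fluoride and mild oxidants.

Step 2
Reactants: 2 1,4-bis(methoxymethoxy)benzene; 3 Cr(CO)6
Product: 6 tetramethylammonium pentacarbonyl[2,5-bis(methoxymethoxy)benzoyl]chromate, via 2,5-bis(methoxymethoxy)phenyllithium 4 (not isolated), via lithium pentacarbonyl[2,5-bis(methoxymethoxy)benzoyl]chromate 5 (not isolated)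
Conditions: n-BuLi, TMEDA, Et2O, 0 °C; Cr(CO)6, Et2O, 0 °C → rt; Me4NBr, H2O
Reagents that add atoms: tetramethylammonium bromide, C[N+](C)(C)C.[Br-]
Why: Directed ortho-metalation next to OMOM (all four ring positions are equivalent), addition of the aryllithium to a CO ligand (first half of the Fischer carbene synthesis) and cation exchange should give a storable acylchromate.

Step 3
Reactants: 7 4-methylpent-3-enoic acid
Product: 9 N-methoxy-N,4-dimethylpent-3-enamide, via 1-(4-methylpent-3-enoyl)imidazole 8 (not isolated)
Conditions: CDI, CH2Cl2, rt; MeNH(OMe)·HCl, rt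
Reagents that add atoms: N,O-dimethylhydroxylamine hydrochloride, CNOC.Cl
Why: Acyl imidazole activation followed by aminolysis (Weinreb amide formation) runs near neutrality, so the β,γ-double bond should stay out of conjugation.

Step 4
Reactants: 9 N-methoxy-N,4-dimethylpent-3-enamide; 10 ethynyl(trimethyl)silane
Product: 12 6-methyl-1-(trimethylsilyl)hept-5-en-1-yn-3-one, via lithium (trimethylsilyl)acetylide 11 (not isolated)
Conditions: n-BuLi, THF, −78 °C; then 9, −78 → 0 °C; aq. NH4Cl, 0 °C
Reagents that add atoms: none
Why: Weinreb ketone synthesis, in which the chelated tetrahedral adduct stops the addition at the ketone stage and a cold buffered quench should avoid isomerisation of the skipped enone.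

Step 5
Reactants: 12 6-methyl-1-(trimethylsilyl)hept-5-en-1-yn-3-one
Product: 13 (3R)-6-methyl-1-(trimethylsilyl)hept-5-en-1-yn-3-ol
Conditions: Ru[(R,R)-TsNCHPhCHPhNH](p-cymene) (cat.), i-PrOH, rt
Reagents that add atoms: none
Why: Noyori asymmetric transfer hydrogenation of an alkynyl ketone under base-free conditions, in which the alkynyl group takes the place usually held by an aryl group in the catalyst's transition state, so the (R,R)-ligand should deliver hydride to the face that gives the R carbinol (catalyst control) without reducing the alkyne or the alkene.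

Step 6
Reactants: 13 (3R)-6-methyl-1-(trimethylsilyl)hept-5-en-1-yn-3-ol
Product: 14 (3R)-6-methylhept-5-en-1-yn-3-ol
Conditions: K2CO3, MeOH, 0 °C → rt
Reagents that add atoms: none
Why: Methanolysis of the C(sp)–Si bond should free the terminal alkyne without touching the carbinol stereocentre.

Step 7
Reactants: 14 (3R)-6-methylhept-5-en-1-yn-3-ol
Product: 15 chloro{[(3R)-6-methylhept-5-en-1-yn-3-yl]oxy}di(propan-2-yl)silane
Conditions: i-Pr2SiCl2 (3 equiv), Et3N, DMAP (cat.), CH2Cl2, 0 °C; filtration, excess silane removed in vacuo, used crude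
Reagents that add atoms: dichlorodi(propan-2-yl)silane, CC(C)[Si](Cl)(Cl)C(C)C
Why: O-Silylation with an excess of the hindered dichlorosilane should stop after one substitution (the usual first stage of a temporary silicon tether) and leave one Si–Cl bond for the acylchromate.

Step 8
Reactants: 6 tetramethylammonium pentacarbonyl[2,5-bis(methoxymethoxy)benzoyl]chromate; 15 chloro{[(3R)-6-methylhept-5-en-1-yn-3-yl]oxy}di(propan-2-yl)silane
Product: 18 (4R)-7,10-bis(methoxymethoxy)-4-(3-methylbut-2-en-1-yl)-2,2-di(propan-2-yl)-4H-naphtho[1,2-d][1,3,2]dioxasilin-6-ol, via silicon-tethered aryl(siloxy)carbene pentacarbonylchromium complex 16 (not isolated), via tricarbonylchromium η6-naphthol complex 17 (not isolated)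
Conditions: CH2Cl2, −30 → 0 °C; then THF (0.005 M), 50 °C, Ar; then air, rt
Reagents that add atoms: none
Why: Proposed new method: the acylchromate oxygen is silylated by 15 to give the aryl(siloxy)carbene complex 16, thermal loss of one CO lets the tethered alkyne insert into the Cr=C bond with its substituted carbon on the carbene carbon (bond C1–C2), a CO ligand then inserts to give an aryl vinylketene, and 6π-electrocyclisation onto ring A followed by tautomerisation forms C4–C4a and the new naphthol ring; the closest known reaction type is the Dötz benzannulation of aryl(alkoxy)carbene–Cr(CO)5 complexes in its intramolecular variant with the alkyne held on the carbene oxygen by a carbon chain, combined with the known O-silylation of acylchromates, and the new element is the one-atom silicon bridge between the carbene oxygen and a propargylic oxygen. The 1,3,2-dioxasiline ring closes in the insertion event in a six-membered exo-dig sense (only the substituted alkyne carbon enters the ring), and ring B closes by the disrotatory 6π-electrocyclisation of the ketene onto the arene. No stereocentre is created and no bond to the propargylic stereocentre is made or broken, so its R configuration is carried through. The step needs the alkyne to insert against its usual intermolecular orientation, which the short tether enforces and which also locks aryl and ketene cis on the new C1=C2 bond as the electrocyclisation requires; it needs a single site of ring closure, secured because the other ortho position of the aryl group carries OMOM; and it needs phenol formation to outrun oligomerisation and capture of the vinylcarbene by the side-chain alkene, which high dilution in THF and the chelating ortho-OMOM group (easy CO loss at moderate temperature) should favour.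

Step 9
Reactants: 18 (4R)-7,10-bis(methoxymethoxy)-4-(3-methylbut-2-en-1-yl)-2,2-di(propan-2-yl)-4H-naphtho[1,2-d][1,3,2]dioxasilin-6-ol
Product: 20 2-[(1R)-1-hydroxy-4-methylpent-3-en-1-yl]-5,8-bis(methoxymethoxy)naphthalene-1,4-dione, via 2-[(1R)-1-hydroxy-4-methylpent-3-en-1-yl]-5,8-bis(methoxymethoxy)naphthalene-1,4-diol 19 (not isolated)
Conditions: TBAF, AcOH, THF, 0 °C; then Ag2O, MgSO4, Et2O, rt
Reagents that add atoms: none
Why: Buffered fluoride should cleave both Si–O bonds of the silylene, and the electron-rich naphthalene-1,4-diol is then oxidised to the quinone by Ag2O, a mild oxidant that should leave the bis-MOM ring A, the alkene and the carbinol alone.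

Step 10
Reactants: 20 2-[(1R)-1-hydroxy-4-methylpent-3-en-1-yl]-5,8-bis(methoxymethoxy)naphthalene-1,4-dione
Product: 21 (1R)-1-[5,8-bis(methoxymethoxy)-1,4-dioxo-1,4-dihydronaphthalen-2-yl]-4-methylpent-3-en-1-yl butanoate
Conditions: (PrCO)2O, DMAP (cat.), pyridine, CH2Cl2, 0 °C
Reagents that add atoms: butanoic anhydride, CCCC(=O)OC(=O)CCC
Why: DMAP-catalysed acylation of the only free hydroxyl group leaves the C–O bond of the stereocentre untouched, so the configuration should be retained.

Step 11
Reactants: 21 (1R)-1-[5,8-bis(methoxymethoxy)-1,4-dioxo-1,4-dihydronaphthalen-2-yl]-4-methylpent-3-en-1-yl butanoate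
Product: 22 butylshikonin
Conditions: TFA, CH2Cl2, 0 °C; aq. NaHCO3
Reagents that add atoms: none
Why: Acidolysis of the two aryl methoxymethyl acetals should be fast because each freed phenol is hydrogen-bonded to the peri carbonyl, while the cold non-nucleophilic medium should spare the ester and the trisubstituted alkene.

## Compound list

1 | hydroquinone (benzene-1,4-diol) | Oc1ccc(O)cc1 | starting material
2 | 1,4-bis(methoxymethoxy)benzene | COCOc1ccc(OCOC)cc1 | intermediate
3 | hexacarbonylchromium, Cr(CO)6 | O=C=[Cr](=C=O)(=C=O)(=C=O)(=C=O)=C=O | starting material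
4 | 2,5-bis(methoxymethoxy)phenyllithium | [Li]c1cc(OCOC)ccc1OCOC | intermediate
5 | lithium pentacarbonyl[2,5-bis(methoxymethoxy)benzoyl]chromate | [Li+].[O-]C(=[Cr](=C=O)(=C=O)(=C=O)(=C=O)=C=O)c1cc(OCOC)ccc1OCOC | intermediate
6 | tetramethylammonium pentacarbonyl[2,5-bis(methoxymethoxy)benzoyl]chromate | C[N+](C)(C)C.[O-]C(=[Cr](=C=O)(=C=O)(=C=O)(=C=O)=C=O)c1cc(OCOC)ccc1OCOC | intermediate
7 | 4-methylpent-3-enoic acid | CC(C)=CCC(=O)O | starting material
8 | 1-(4-methylpent-3-enoyl)imidazole | CC(C)=CCC(=O)n1ccnc1 | intermediate
9 | N-methoxy-N,4-dimethylpent-3-enamide | CC(C)=CCC(=O)N(C)OC | intermediate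
10 | ethynyl(trimethyl)silane | C#C[Si](C)(C)C | starting material
11 | lithium (trimethylsilyl)acetylide | [Li]C#C[Si](C)(C)C | intermediate
12 | 6-methyl-1-(trimethylsilyl)hept-5-en-1-yn-3-one | CC(C)=CCC(=O)C#C[Si](C)(C)C | intermediate
13 | (3R)-6-methyl-1-(trimethylsilyl)hept-5-en-1-yn-3-ol | O[C@H](CC=C(C)C)C#C[Si](C)(C)C | intermediate
14 | (3R)-6-methylhept-5-en-1-yn-3-ol | O[C@H](CC=C(C)C)C#C | intermediate
15 | chloro{[(3R)-6-methylhept-5-en-1-yn-3-yl]oxy}di(propan-2-yl)silane | CC(C)[Si](Cl)(C(C)C)O[C@H](CC=C(C)C)C#C | intermediate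
16 | pentacarbonyl{[2,5-bis(methoxymethoxy)phenyl][({[(3R)-6-methylhept-5-en-1-yn-3-yl]oxy}di(propan-2-yl)silyl)oxy]methylidene}chromium | O=C=[Cr](=C=O)(=C=O)(=C=O)(=C=O)=C(O[Si](C(C)C)(C(C)C)O[C@H](CC=C(C)C)C#C)c1cc(OCOC)ccc1OCOC | intermediate
17 | tricarbonylchromium η6-complex of 18 (metal on the new ring; written as arene and Cr(CO)3 joined by a dot) | CC(C)[Si]1(C(C)C)O[C@H](CC=C(C)C)c2cc(O)c3c(OCOC)ccc(OCOC)c3c2O1.O=C=[Cr](=C=O)=C=O | intermediate
18 | (4R)-7,10-bis(methoxymethoxy)-4-(3-methylbut-2-en-1-yl)-2,2-di(propan-2-yl)-4H-naphtho[1,2-d][1,3,2]dioxasilin-6-ol (silylene bridging the C1 oxygen and the C1′ oxygen; free OH on C4) | CC(C)[Si]1(C(C)C)O[C@H](CC=C(C)C)c2cc(O)c3c(OCOC)ccc(OCOC)c3c2O1 | intermediate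
19 | 2-[(1R)-1-hydroxy-4-methylpent-3-en-1-yl]-5,8-bis(methoxymethoxy)naphthalene-1,4-diol | O[C@H](CC=C(C)C)c1cc(O)c2c(OCOC)ccc(OCOC)c2c1O | intermediate
20 | 2-[(1R)-1-hydroxy-4-methylpent-3-en-1-yl]-5,8-bis(methoxymethoxy)naphthalene-1,4-dione | O[C@H](CC=C(C)C)C1=CC(=O)c2c(OCOC)ccc(OCOC)c2C1=O | intermediate
21 | (1R)-1-[5,8-bis(methoxymethoxy)-1,4-dioxo-1,4-dihydronaphthalen-2-yl]-4-methylpent-3-en-1-yl butanoate | CCCC(=O)O[C@H](CC=C(C)C)C1=CC(=O)c2c(OCOC)ccc(OCOC)c2C1=O | intermediate
22 | butylshikonin, (1R)-1-(5,8-dihydroxy-1,4-dioxo-1,4-dihydronaphthalen-2-yl)-4-methylpent-3-en-1-yl butanoate | CCCC(=O)O[C@H](CC=C(C)C)C1=CC(=O)c2c(O)ccc(O)c2C1=O | target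

## Step count and risks

Total step count: 11. Longest linear sequence: 9 steps (steps 3 to 11, from 4-methylpent-3-enoic acid).

**Step 8 (key step, proposed new method).** The siloxycarbene complex may hydrolyse or decay thermally before the alkyne inserts, the hindered chlorosilane may silylate the acylchromate too slowly, and the vinylcarbene may be captured by the side-chain alkene or react intermolecularly. The fallback sets out from 6 and 14 and comes back at 20, using the established intermolecular benzannulation. O-Methylation of 6 with Me3OBF4 in CH2Cl2 should give the methoxycarbene complex pentacarbonyl{[2,5-bis(methoxymethoxy)phenyl](methoxy)methylidene}chromium F1. Alcohol 14 is protected with TBSCl and imidazole as tert-butyl(dimethyl){[(3R)-6-methylhept-5-en-1-yn-3-yl]oxy}silane F2. Heating F1 and F2 in THF at 50 °C should give the tricarbonylchromium η6-complex of the naphthol F3 and, after exposure to air, the free 2-[(1R)-1-{[tert-butyl(dimethyl)silyl]oxy}-4-methylpent-3-en-1-yl]-4-methoxy-5,8-bis(methoxymethoxy)naphthalen-1-ol F4. Here the alkyne takes its usual intermolecular orientation (side chain next to the new hydroxyl group), which leads to the same quinone because ring A is symmetric. Oxidative demethylation with PhI(OAc)2 in MeCN/H2O should give 2-[(1R)-1-{[tert-butyl(dimethyl)silyl]oxy}-4-methylpent-3-en-1-yl]-5,8-bis(methoxymethoxy)naphthalene-1,4-dione F5, and HF·pyridine in THF then gives 20.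

**Step 11.** Once the naphthazarin is unmasked, acid may promote loss or migration of the acyloxy group on C1′ (the free naphthazarin can tautomerise so that C1′ becomes benzylic to an electron-rich ring) or addition to the alkene. The fallback sets out from 20 and comes back at 22, changing the order so that no ester is present during acidolysis. The MOM ethers of 20 are cleaved first (TFA, CH2Cl2, 0 °C) to give (R)-shikonin, 5,8-dihydroxy-2-[(1R)-1-hydroxy-4-methylpent-3-en-1-yl]naphthalene-1,4-dione F6. A Steglich esterification (butanoic acid, DCC, DMAP, CH2Cl2, 0 °C) should then acylate only the side-chain hydroxyl group, because the two phenols are tied up in hydrogen bonds to the quinone carbonyls, giving 22.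

**Step 5.** The skipped enone may isomerise into conjugation, or hydride delivery may show poor facial selectivity. The fallback sets out from 12 and comes back at 14, replacing asymmetric catalysis by resolution. Luche reduction of 12 (NaBH4, CeCl3·7H2O, MeOH, −78 °C) should give racemic 6-methyl-1-(trimethylsilyl)hept-5-en-1-yn-3-ol F7, and K2CO3 in MeOH then gives racemic 6-methylhept-5-en-1-yn-3-ol F8. Kinetic resolution with immobilised Candida antarctica lipase B and vinyl acetate in hexane is expected, from the usual size rule for lipases on secondary alcohols (ethynyl as the smaller group), to acetylate the S enantiomer to (3S)-6-methylhept-5-en-1-yn-3-yl acetate F9 and to leave 14, which is separated by chromatography.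

## Further compounds

F1 | step 8 | pentacarbonyl{[2,5-bis(methoxymethoxy)phenyl](methoxy)methylidene}chromium | COC(=[Cr](=C=O)(=C=O)(=C=O)(=C=O)=C=O)c1cc(OCOC)ccc1OCOC
F2 | step 8 | tert-butyl(dimethyl){[(3R)-6-methylhept-5-en-1-yn-3-yl]oxy}silane | CC(C)(C)[Si](C)(C)O[C@H](CC=C(C)C)C#C
F3 | step 8 | tricarbonylchromium η6-complex of F4 (written as arene and Cr(CO)3 joined by a dot) | CC(C)(C)[Si](C)(C)O[C@H](CC=C(C)C)c1cc(OC)c2c(OCOC)ccc(OCOC)c2c1O.O=C=[Cr](=C=O)=C=O
F4 | step 8 | 2-[(1R)-1-{[tert-butyl(dimethyl)silyl]oxy}-4-methylpent-3-en-1-yl]-4-methoxy-5,8-bis(methoxymethoxy)naphthalen-1-ol | CC(C)(C)[Si](C)(C)O[C@H](CC=C(C)C)c1cc(OC)c2c(OCOC)ccc(OCOC)c2c1O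
F5 | step 8 | 2-[(1R)-1-{[tert-butyl(dimethyl)silyl]oxy}-4-methylpent-3-en-1-yl]-5,8-bis(methoxymethoxy)naphthalene-1,4-dione | CC(C)(C)[Si](C)(C)O[C@H](CC=C(C)C)C1=CC(=O)c2c(OCOC)ccc(OCOC)c2C1=O
F6 | step 11 | (R)-shikonin, 5,8-dihydroxy-2-[(1R)-1-hydroxy-4-methylpent-3-en-1-yl]naphthalene-1,4-dione | O[C@H](CC=C(C)C)C1=CC(=O)c2c(O)ccc(O)c2C1=O
F7 | step 5 | racemic 6-methyl-1-(trimethylsilyl)hept-5-en-1-yn-3-ol | CC(C)=CCC(O)C#C[Si](C)(C)C
F8 | step 5 | racemic 6-methylhept-5-en-1-yn-3-ol | CC(C)=CCC(O)C#C
F9 | step 5 | (3S)-6-methylhept-5-en-1-yn-3-yl acetate | CC(=O)O[C@@H](CC=C(C)C)C#C
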